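Readings and results are simulated with constants of no real substance; noise was put on by code.

5 questions stand on these flasks, and one quantity served me for the two where substrate goes in slowly.

| flask | substrate | reagent | catalyst | remark | time |
|---|---|---|---|---|---|
| east | 0.10 M | 0.20 M | 0.50 mM | run made earlier |  |
| south | 0.10 M | 0.10 M | 0.50 mM | run made earlier |  |
| west | 0.10 M | 0.40 M | 0.50 mM | run made earlier |  |
| south-east | 0.10 M | 0.20 M | 1 mM | run made earlier |  |
| violet | 0.10 M | 0.200 M (fed, over 12 min) | 0.50 mM | all else is in the flask from the start; the feed brings no volume worth counting | 20 min |
| grey | 0.10 M | 0.200 M | 0.50 mM | everything together at the start | 20 min |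
| ochre | 0.10 M (in portions, 5, over 12 min) | 0.200 M | 0.50 mM | first portion at the start, last at 12 min | 20 min |
| teal | 0.10 M (fed, over 12 min) | 0.200 M | 0.50 mM | all else is in the flask from the start; the feed brings no volume worth counting | 20 min |

- east (time / min: target / %, substrate / %): 1.00: 20.8, 2.5; 3.00: 54.7, 0.7; 6.00: 76.7, 0; 8.00: 84.3, 0; 12.0: 91.9, 0
- south (time / min: target / %, substrate / %): 4.00: 39.4, 0; 8.00: 57.5, 0; 12.0: 66.6, 0.3; 15.0: 72.5, 0.2; 20.0: 77.2, 0.1
- west (time / min: target / %, substrate / %): 2.00: 64.2, 0.1; 5.00: 91.2, 0; 10.0: 97.2, 0.2; 15.0: 97.1, 0.6; 20.0: 97.2, 0
- south-east (time / min: target / %, substrate / %): 2.00: 64.9, 0; 5.00: 89.9, 0; 10.0: 97.8, 0; 15.0: 99.1, 0; 20.0: 99.1, 0.4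

(readings scatter by 0.3 percentage points)



- which flask leads in amount of target, in percent of the substrate charged ("all alike" within 1.5 percentage points) (violet / grey / ochre / teal / all alike)
- how much target is there at the end, in percent of the substrate charged: violet
- how much target is there at the end, in percent of the substrate charged: grey
- how much target is there at the end, in percent of the substrate charged: ochre
- how much target is there at the end, in percent of the substrate charged: teal

In the east run substrate fell to 2.5% after 1.00 min, so at this catalyst level it lived about 0.271 min. The west run levelled at 97.2%, a gap of 2.80%, and I read that gap as target yield lost where substrate meets target already standing, one substrate and one target going together, so that each such meeting costs the yield two units. West target closed on its plateau at 0.568 /min, so a substrate in west met on average about 0.00770 M of target during its life. I therefore defined the toll, the share of the target yield lost, both units of each meeting counted, per unit of target concentration a substrate meets at this catalyst level, and read it as 3.64 /M.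

In teal a fed substrate meets on average the target from the earlier part of the charge, aged a third of the feed time, 4.00 min, when the east curve stands near 62.0%. That mean, 0.0310 M, is half of the charge at that yield; it errs high since the curve bends over, and I took the same mean for ochre's even portions. The toll then costs about 11.3%, which left me near 88.7% in both, lower than the forecast's low end for teal.

The forecast chose grey, with violet 93.3%, grey 96.8%, ochre 92.2% and teal 91.8% (range 90% to 93.5%), holding ochre to “same mean addition time as teal”.

The flasks gave grey in the lead: violet 95.1%, grey 97.0%, ochre 83.8%, teal 84.9%.

    substrate + catalyst → catalyst + intermediate (k = 7000 /M/min)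
    substrate + target → side product (k = 6.60 /M/min)
    reagent + catalyst + intermediate → catalyst + target (k = 3600 /M²/min)

In teal, substrate turned into intermediate and was taken by target side by side through the feed, so at 12.0 min target stood at 61.4% and side product at 9.31%. Afterwards side product reached 9.76% while reagent carried intermediate down to 5.30% at 20.0 min. The toll's 11.3% of target yield stands against that side product, whose percentage counts two units of the charge in each side product. Scaled to the neighbour of ochre charged with 0.17 M of substrate, the toll gives 19.2%. That neighbour held 15.2% of side product and 73.1% of target at 20.0 min.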